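## Retrosynthetic overview

1. The target comes from a twofold SeO2 allylic hydroxylation (C3, C9) of the 6-hydroxy bis-exo-methylene hydroazulene, which comes from hydride reduction of the C6 ketone.
2. The seven-membered ring comes from a one-carbon ring expansion (1,2-alkyl shift) of a trans-hydrindan-4-one by the side-chain diazoalkane: C7 is inserted between C6 and C8, which joins the two halves and sets C7.
3. The trans-hydrindanone comes from (R)-4-silyloxycyclohexenone by conjugate addition/allylation (C5 and C1 trans), ring-closing metathesis (five-membered ring), methylenation and protodesilylation (both exo-methylenes).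
4. The side chain comes from prenal and methallyl MOM ether (alkoxyallylboration, syn-diol), then Rh-catalysed hydroboration (C11), oxidation and N-silylhydrazone formation.
5. Ring order: six-membered ring (bought), then five-membered ring (metathesis), then the six is expanded to the seven.

Numbering used below: five-membered ring C1–C5 (C3–OH, C4=CH2), seven-membered ring C1, C5–C10 (C6–OH, C7 side chain, C9–OH, C10=CH2), side chain C11–C15; H-5 is α, H-1 is β.

Assumption: (R)-4-(tert-butyldimethylsilyloxy)cyclohex-2-en-1-one and 3-(methoxymethoxy)-2-methylprop-1-ene are bought as such (silyl and methoxymethyl are protecting groups on cores of eight and five heavy atoms).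

## Route

Step 1
Reactants: 1 (R)-4-[(tert-butyldimethylsilyl)oxy]cyclohex-2-en-1-one; 2 (2-bromoprop-2-en-1-yl)trimethylsilane; 3 3-iodoprop-1-ene
Product: 6 (2R,3S,4R)-4-[(tert-butyldimethylsilyl)oxy]-2-(prop-2-en-1-yl)-3-[3-(trimethylsilyl)prop-1-en-2-yl]cyclohexan-1-one, via Grignard reagent 4 (not isolated), via magnesium enolate 5 (not isolated)
Conditions: 2, Mg, THF, 25 °C; CuBr·SMe2 (10 mol%), 1, THF, −78 °C; then 3, DMPU, −78 → 0 °C
Reagents that add atoms: none
Why: Copper-catalysed conjugate addition of the alkenyl Grignard reagent occurs anti to the silyloxy group and the enolate is then allylated anti to the new substituent (tandem 1,4-addition/enolate alkylation), so C5 and C1 become trans and their absolute configuration follows from the purchased stereocentre.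

Step 2
Reactants: 6 (2R,3S,4R)-4-[(tert-butyldimethylsilyl)oxy]-2-(prop-2-en-1-yl)-3-[3-(trimethylsilyl)prop-1-en-2-yl]cyclohexan-1-one
Product: 7 (3aS,4R,7aR)-4-[(tert-butyldimethylsilyl)oxy]-3-[(trimethylsilyl)methyl]-1,3a,4,5,6,7a-hexahydro-7H-inden-7-one
Conditions: second-generation Grubbs catalyst RuCl2(=CHPh)(PCy3)(H2IMes) (5 mol%), CH2Cl2, 40 °C
Reagents that add atoms: none
Why: Ring-closing metathesis between the allyl group and the 1,1-disubstituted alkene closes the cyclopentene at C3=C4, away from the two ring-fusion carbons, so the trans fusion set in step 1 is kept and a cyclic allylsilane results.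

Step 3
Reactants: 7 (3aS,4R,7aR)-4-[(tert-butyldimethylsilyl)oxy]-3-[(trimethylsilyl)methyl]-1,3a,4,5,6,7a-hexahydro-7H-inden-7-one
Product: 8 tert-butyldimethyl{[(3aS,4R,7aR)-7-methylidene-3-[(trimethylsilyl)methyl]-3a,4,5,6,7,7a-hexahydro-1H-inden-4-yl]oxy}silane
Conditions: Ph3PCH3Br, KOtBu, THF, 0 → 25 °C
Reagents that add atoms: methyltriphenylphosphonium bromide, C[P+](c1ccccc1)(c1ccccc1)c1ccccc1.[Br-]
Why: Wittig methylenation converts the C10 ketone into the exo-methylene; the adjacent C1 centre is not scrambled because the trans-fused arrangement is also the thermodynamic one for a ketone in the six-membered ring.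

Step 4
Reactants: 8 tert-butyldimethyl{[(3aS,4R,7aR)-7-methylidene-3-[(trimethylsilyl)methyl]-3a,4,5,6,7,7a-hexahydro-1H-inden-4-yl]oxy}silane
Product: 9 (3aS,4R,7aR)-3,7-dimethylideneoctahydro-1H-inden-4-ol
Conditions: 48% aq. HF, MeCN, 0 → 25 °C
Reagents that add atoms: none
Why: SE2' protodesilylation of the allylsilane (proton at C3, loss of Me3Si) moves the alkene regiospecifically to the exocyclic C4=CH2 position, and the same reagent cleaves the silyl ether.

Step 5
Reactants: 9 (3aS,4R,7aR)-3,7-dimethylideneoctahydro-1H-inden-4-ol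
Product: 10 (3aS,7aR)-3,7-dimethylideneoctahydro-4H-inden-4-one
Conditions: Dess–Martin periodinane, pyridine, CH2Cl2, 0 °C
Reagents that add atoms: none
Why: Buffered Dess–Martin oxidation gives the C6 ketone under neutral conditions, which avoid epimerisation at C5 or migration of the β,γ-alkene into conjugation; the ketone is used at once.

Step 6
Reactants: 11 3-(methoxymethoxy)-2-methylprop-1-ene; 12 3-methylbut-2-enal
Product: 16 (3S,4S)-3-(methoxymethoxy)-2,6-dimethylhepta-1,5-dien-4-ol, via allyllithium 13 (not isolated), via allylborane 14 (not isolated), via borinate 15 (not isolated)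
Conditions: 11, s-BuLi, THF, −78 °C; (+)-Ipc2BOMe; BF3·OEt2; 12, −78 °C; then NaOH, H2O2, 0 °C
Reagents that add atoms: none
Why: Brown-type alkoxyallylboration through a chair transition state: the (Z)-γ-alkoxyallylborane gives the syn-diol relationship (C12, C13) and the isopinocampheyl groups derived from (−)-α-pinene direct attack to the Re face of the aldehyde (13S).

Step 7
Reactants: 16 (3S,4S)-3-(methoxymethoxy)-2,6-dimethylhepta-1,5-dien-4-ol
Product: 17 (3S,4S)-2,6-dimethylhepta-1,5-diene-3,4-diol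
Conditions: ZnBr2, n-PrSH, CH2Cl2, 0 °C
Reagents that add atoms: none
Why: Lewis acid/thiol acetal exchange removes the MOM group within minutes at 0 °C, which is mild enough for the doubly allylic diol.

Step 8
Reactants: 17 (3S,4S)-2,6-dimethylhepta-1,5-diene-3,4-diol
Product: 18 (3S,4S)-2,6-dimethylhepta-1,5-diene-3,4-diyl diacetate
Conditions: Ac2O, pyridine, DMAP (cat.), CH2Cl2, 0 → 25 °C
Reagents that add atoms: acetic anhydride, CC(=O)OC(C)=O
Why: Standard DMAP-catalysed acylation installs both acetates of the target before any ring hydroxyl exists, so no later differentiation is needed.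

Step 9
Reactants: 18 (3S,4S)-2,6-dimethylhepta-1,5-diene-3,4-diyl diacetate
Product: 20 (2R,3S,4S)-1-hydroxy-2,6-dimethylhept-5-ene-3,4-diyl diacetate, via catechol boronate 19 (not isolated)
Conditions: catecholborane, RhCl(PPh3)3 (3 mol%), THF, −20 → 25 °C; then pH 7 buffer, H2O2, 0 °C
Reagents that add atoms: catecholborane, B1Oc2ccccc2O1 (boron of 19); hydrogen peroxide, OO (hydroxyl oxygen of 20)
Why: Rhodium-catalysed hydroboration is anti-Markovnikov, leaves the trisubstituted alkene alone and gives the 2,3-syn product next to an allylic acyloxy group (the opposite sense to uncatalysed hydroboration), which sets C11; neutral oxidation spares the acetates.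

Step 10
Reactants: 20 (2R,3S,4S)-1-hydroxy-2,6-dimethylhept-5-ene-3,4-diyl diacetate
Product: 21 (2S,3S,4S)-2,6-dimethyl-1-oxohept-5-ene-3,4-diyl diacetate
Conditions: Dess–Martin periodinane, pyridine, CH2Cl2, 0 °C
Reagents that add atoms: none
Why: Buffered Dess–Martin oxidation gives the α-branched aldehyde without epimerisation or β-elimination of acetate.

Step 11
Reactants: 21 (2S,3S,4S)-2,6-dimethyl-1-oxohept-5-ene-3,4-diyl diacetate
Product: 22 (2R,3S,4S)-1-[(E)-2-(tert-butyldimethylsilyl)hydrazinylidene]-2,6-dimethylhept-5-ene-3,4-diyl diacetate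
Conditions: TBSNHNHTBS, Sc(OTf)3 (0.01 mol%), CH2Cl2, 0 → 25 °C
Reagents that add atoms: 1,2-bis(tert-butyldimethylsilyl)hydrazine, CC(C)(C)[Si](C)(C)NN[Si](C)(C)C(C)(C)C
Why: Lewis acid-catalysed N-silylhydrazone formation is neutral, gives no azine and leaves the acetates and the α-stereocentre intact, providing a storable diazo precursor.

Step 12
Reactants: 10 (3aS,7aR)-3,7-dimethylideneoctahydro-4H-inden-4-one; 22 (2R,3S,4S)-1-[(E)-2-(tert-butyldimethylsilyl)hydrazinylidene]-2,6-dimethylhept-5-ene-3,4-diyl diacetate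
Product: 24 (2R,3S,4S)-2-[(3aS,5S,8aR)-3,8-dimethylidene-4-oxodecahydroazulen-5-yl]-6-methylhept-5-ene-3,4-diyl diacetate, via diazoalkane 23 (not isolated)
Conditions: 22, PhIF2, 2-chloropyridine, CH2Cl2, −78 °C; cold filtration through K2CO3; then 10, Sc(OTf)3 (10 mol%), Ph-PyBOX (12 mol%, matched enantiomer), toluene, −78 → −40 °C
Reagents that add atoms: none
Why: Proposed new method: a chiral trivalent-scandium Lewis acid activates ketone 10, the α-branched non-stabilised diazoalkane adds by equatorial approach to give a β-oxido diazonium ion, and the less substituted C8 migrates anti to the departing N2 (1,2-alkyl shift, one-carbon ring expansion), forming C6–C7 and C7–C8; in the migrating rotamer the side chain lies anti to the bulky scandium-bound oxygen, which gives the 7α configuration, and the ligand enantiomer is chosen to reinforce this; the closest known reaction is the Sc(OTf)3-catalysed homologation of simple cycloalkanones with aryl- and alkyldiazomethanes, which has not been shown for a fully functionalised chiral diazoalkane, for a β,γ-unsaturated bicyclic ketone or with ligand-controlled diastereoselection.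

Step 13
Reactants: 24 (2R,3S,4S)-2-[(3aS,5S,8aR)-3,8-dimethylidene-4-oxodecahydroazulen-5-yl]-6-methylhept-5-ene-3,4-diyl diacetate
Product: 25 (2R,3S,4S)-2-[(3aS,4R,5S,8aR)-4-hydroxy-3,8-dimethylidenedecahydroazulen-5-yl]-6-methylhept-5-ene-3,4-diyl diacetate
Conditions: LiBH(s-Bu)3, THF, −78 °C; H2O quench
Reagents that add atoms: none
Why: Bulky hydride reduction of the crude ketone: the C7 side chain is pseudo-axial on the α face (trans to the ring-fusion substituent across the carbonyl), so hydride enters from the β face and gives the 6α-alcohol cis to the side chain, while the low temperature spares the acetates and the epimerisable C5 and C7.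

Step 14
Reactants: 25 (2R,3S,4S)-2-[(3aS,4R,5S,8aR)-4-hydroxy-3,8-dimethylidenedecahydroazulen-5-yl]-6-methylhept-5-ene-3,4-diyl diacetate
Product: 26 (2R,3S,4S)-2-[(2S,3aS,4R,5S,7R,8aR)-2,4,7-trihydroxy-3,8-dimethylidenedecahydroazulen-5-yl]-6-methylhept-5-ene-3,4-diyl diacetate
Conditions: SeO2 (0.5 equiv), t-BuOOH (4 equiv), CH2Cl2, 0 → 25 °C
Reagents that add atoms: selenium dioxide, O=[Se]=O (oxygen carrier); tert-butyl hydroperoxide, CC(C)(C)OO (terminal oxidant)
Why: Twofold SeO2 allylic hydroxylation (ene reaction, then [2,3]-shift) attacks the ring CH2 next to each exo-methylene in preference to the ring-fusion CH and delivers oxygen on the face opposite the neighbouring ring branch, cis to the adjacent ring-fusion hydrogen (3α and 9β, the latter also anti to the α side chain); the side-chain alkene is deactivated by its allylic acetoxy group.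

## Compound list

1 | (R)-4-[(tert-butyldimethylsilyl)oxy]cyclohex-2-en-1-one | O=C1C=C[C@H](O[Si](C)(C)C(C)(C)C)CC1 | starting material
2 | (2-bromoprop-2-en-1-yl)trimethylsilane | C=C(Br)C[Si](C)(C)C | starting material
3 | 3-iodoprop-1-ene | C=CCI | starting material
4 | [3-(trimethylsilyl)prop-1-en-2-yl]magnesium bromide | C=C([Mg]Br)C[Si](C)(C)C | intermediate
5 | bromomagnesium (3S,4R)-4-[(tert-butyldimethylsilyl)oxy]-3-[3-(trimethylsilyl)prop-1-en-2-yl]cyclohex-1-en-1-olate | Br[Mg]OC1=C[C@@H](C(=C)C[Si](C)(C)C)[C@H](O[Si](C)(C)C(C)(C)C)CC1 | intermediate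
6 | (2R,3S,4R)-4-[(tert-butyldimethylsilyl)oxy]-2-(prop-2-en-1-yl)-3-[3-(trimethylsilyl)prop-1-en-2-yl]cyclohexan-1-one | O=C1[C@H](CC=C)[C@@H](C(=C)C[Si](C)(C)C)[C@H](O[Si](C)(C)C(C)(C)C)CC1 | intermediate
7 | (3aS,4R,7aR)-4-[(tert-butyldimethylsilyl)oxy]-3-[(trimethylsilyl)methyl]-1,3a,4,5,6,7a-hexahydro-7H-inden-7-one | C[Si](C)(C)CC=1[C@H]2[C@H](O[Si](C)(C)C(C)(C)C)CCC(=O)[C@@H]2CC=1 | intermediate
8 | tert-butyldimethyl{[(3aS,4R,7aR)-7-methylidene-3-[(trimethylsilyl)methyl]-3a,4,5,6,7,7a-hexahydro-1H-inden-4-yl]oxy}silane | C[Si](C)(C)CC=1[C@H]2[C@H](O[Si](C)(C)C(C)(C)C)CCC(=C)[C@@H]2CC=1 | intermediate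
9 | (3aS,4R,7aR)-3,7-dimethylideneoctahydro-1H-inden-4-ol | C=C1[C@H]2[C@H](O)CCC(=C)[C@@H]2CC1 | intermediate
10 | (3aS,7aR)-3,7-dimethylideneoctahydro-4H-inden-4-one | C=C1[C@H]2C(=O)CCC(=C)[C@@H]2CC1 | intermediate
11 | 3-(methoxymethoxy)-2-methylprop-1-ene | C=C(C)COCOC | starting material
12 | 3-methylbut-2-enal | CC(C)=CC=O | starting material
13 | (Z)-[3-(methoxymethoxy)-2-methylprop-2-en-1-yl]lithium | [Li]C/C(C)=C\OCOC | intermediate
14 | [(Z)-3-(methoxymethoxy)-2-methylprop-2-en-1-yl]bis(isopinocampheyl)borane (Ipc groups from (−)-α-pinene) | COCO/C=C(/C)CB([C@H]1C[C@H]2C[C@@H]([C@@H]1C)C2(C)C)[C@H]1C[C@H]2C[C@@H]([C@@H]1C)C2(C)C | intermediate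
15 | bis(isopinocampheyl)borinic ester of 16 | C=C(C)[C@H](OCOC)[C@H](C=C(C)C)OB([C@H]1C[C@H]2C[C@@H]([C@@H]1C)C2(C)C)[C@H]1C[C@H]2C[C@@H]([C@@H]1C)C2(C)C | intermediate
16 | (3S,4S)-3-(methoxymethoxy)-2,6-dimethylhepta-1,5-dien-4-ol | C=C(C)[C@H](OCOC)[C@H](C=C(C)C)O | intermediate
17 | (3S,4S)-2,6-dimethylhepta-1,5-diene-3,4-diol | C=C(C)[C@H](O)[C@H](C=C(C)C)O | intermediate
18 | (3S,4S)-2,6-dimethylhepta-1,5-diene-3,4-diyl diacetate | C=C(C)[C@H](OC(C)=O)[C@H](C=C(C)C)OC(C)=O | intermediate
19 | (2R,3S,4S)-1-(1,3,2-benzodioxaborol-2-yl)-2,6-dimethylhept-5-ene-3,4-diyl diacetate | B1(Oc2ccccc2O1)C[C@@H](C)[C@H](OC(C)=O)[C@H](C=C(C)C)OC(C)=O | intermediate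
20 | (2R,3S,4S)-1-hydroxy-2,6-dimethylhept-5-ene-3,4-diyl diacetate | OC[C@@H](C)[C@H](OC(C)=O)[C@H](C=C(C)C)OC(C)=O | intermediate
21 | (2S,3S,4S)-2,6-dimethyl-1-oxohept-5-ene-3,4-diyl diacetate | O=C[C@@H](C)[C@H](OC(C)=O)[C@H](C=C(C)C)OC(C)=O | intermediate
22 | (2R,3S,4S)-1-[(E)-2-(tert-butyldimethylsilyl)hydrazinylidene]-2,6-dimethylhept-5-ene-3,4-diyl diacetate | CC(C)(C)[Si](C)(C)N/N=C/[C@@H](C)[C@H](OC(C)=O)[C@H](C=C(C)C)OC(C)=O | intermediate
23 | (2R,3S,4S)-1-diazo-2,6-dimethylhept-5-ene-3,4-diyl diacetate | [N-]=[N+]=C[C@@H](C)[C@H](OC(C)=O)[C@H](C=C(C)C)OC(C)=O | intermediate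
24 | (2R,3S,4S)-2-[(3aS,5S,8aR)-3,8-dimethylidene-4-oxodecahydroazulen-5-yl]-6-methylhept-5-ene-3,4-diyl diacetate | C=C1[C@H]2C(=O)[C@H]([C@@H](C)[C@H](OC(C)=O)[C@H](C=C(C)C)OC(C)=O)CCC(=C)[C@@H]2CC1 | intermediate
25 | (2R,3S,4S)-2-[(3aS,4R,5S,8aR)-4-hydroxy-3,8-dimethylidenedecahydroazulen-5-yl]-6-methylhept-5-ene-3,4-diyl diacetate | C=C1[C@H]2[C@H](O)[C@H]([C@@H](C)[C@H](OC(C)=O)[C@H](C=C(C)C)OC(C)=O)CCC(=C)[C@@H]2CC1 | intermediate
26 | (2R,3S,4S)-2-[(2S,3aS,4R,5S,7R,8aR)-2,4,7-trihydroxy-3,8-dimethylidenedecahydroazulen-5-yl]-6-methylhept-5-ene-3,4-diyl diacetate | C=C1[C@H]2[C@H](O)[C@H]([C@@H](C)[C@H](OC(C)=O)[C@H](C=C(C)C)OC(C)=O)C[C@@H](O)C(=C)[C@@H]2C[C@@H]1O | target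

## Step count and risks

Total step count: 14. Longest linear sequence: 9 steps (steps 6 to 14); the ring half joins after 5 steps.

Steps most likely to fail:

Step 12 (the proposed new ring-expansion coupling; risks are catalyst poisoning, wrong C7 epimer, C5 migration). The fallback is a classical Tiffeneau–Demjanov ring expansion, known chemistry, which sets out from alcohol 20 and ketone 10 and comes back at ketone 24. Alcohol 20 is converted with I2, PPh3 and imidazole into (2S,3S,4S)-1-iodo-2,6-dimethylhept-5-ene-3,4-diyl diacetate F1. AgNO2 in Et2O gives (2R,3S,4S)-2,6-dimethyl-1-nitrohept-5-ene-3,4-diyl diacetate F2. A tetramethylguanidine-catalysed nitro-aldol addition of F2 to 10 gives the β-nitro alcohol F3 (epimers at the two new centres). Zn in AcOH reduces it to the β-amino alcohol F4. NaNO2 in aqueous AcOH at 0 °C then generates the same β-hydroxy diazonium ion, and migration of C8 gives 24 after separation of the C7 epimers.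

Step 14 (twofold allylic hydroxylation with the side-chain alkene present; risks are chemoselectivity, over-oxidation and facial control on the flexible ring). The fallback hydroxylates before the halves are joined; it sets out from ketone 10 and comes back at target 26. SeO2/t-BuOOH on the rigid chair of 10 gives (2S,3aS,6R,7aR)-2,6-dihydroxy-3,7-dimethylideneoctahydro-4H-inden-4-one F5 (axial 9β-OH, 3α-OH). TBSOTf and 2,6-lutidine give the bis-silyl ether (2S,3aS,6R,7aR)-2,6-bis[(tert-butyldimethylsilyl)oxy]-3,7-dimethylideneoctahydro-4H-inden-4-one F6. Ring expansion with 22 under the conditions of step 12 gives the 3,9-bis-silyl ether of the 6-ketone F7. LiBH(s-Bu)3 gives the 3,9-bis-silyl ether of the target F8. HF·pyridine in THF removes both silyl groups without touching the acetates and gives 26.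

Step 13 (facial selectivity of the reduction next to two epimerisable centres). The fallback corrects the centre after the fact; it sets out from ketone 24 and comes back at alcohol 25. If hydride enters from the α face, the 6β-alcohol, the C6 epimer of 25 F9, is formed. Mitsunobu inversion with chloroacetic acid, PPh3 and DIAD gives the 6α-chloroacetate of 25 F10. Thiourea and NaHCO3 in EtOH cleave only the chloroacetate and give 25.

## Further compounds

F1 | step 12 | (2S,3S,4S)-1-iodo-2,6-dimethylhept-5-ene-3,4-diyl diacetate | IC[C@@H](C)[C@H](OC(C)=O)[C@H](C=C(C)C)OC(C)=O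
F2 | step 12 | (2R,3S,4S)-2,6-dimethyl-1-nitrohept-5-ene-3,4-diyl diacetate | [O-][N+](=O)C[C@@H](C)[C@H](OC(C)=O)[C@H](C=C(C)C)OC(C)=O
F3 | step 12 | β-nitro alcohol from F2 and 10 (epimers at the carbinol and nitro-bearing carbons) | C=C1[C@H]2C(O)(C([N+](=O)[O-])[C@@H](C)[C@H](OC(C)=O)[C@H](C=C(C)C)OC(C)=O)CCC(=C)[C@@H]2CC1
F4 | step 12 | β-amino alcohol from F3 (epimers at the carbinol and amino-bearing carbons) | C=C1[C@H]2C(O)(C(N)[C@@H](C)[C@H](OC(C)=O)[C@H](C=C(C)C)OC(C)=O)CCC(=C)[C@@H]2CC1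
F5 | step 14 | (2S,3aS,6R,7aR)-2,6-dihydroxy-3,7-dimethylideneoctahydro-4H-inden-4-one | C=C1[C@H]2C(=O)C[C@@H](O)C(=C)[C@@H]2C[C@@H]1O
F6 | step 14 | (2S,3aS,6R,7aR)-2,6-bis[(tert-butyldimethylsilyl)oxy]-3,7-dimethylideneoctahydro-4H-inden-4-one | C=C1[C@H]2C(=O)C[C@@H](O[Si](C)(C)C(C)(C)C)C(=C)[C@@H]2C[C@@H]1O[Si](C)(C)C(C)(C)C
F7 | step 14 | 3,9-bis(tert-butyldimethylsilyl) ether of the 6-ketone of the target | C=C1[C@H]2C(=O)[C@H]([C@@H](C)[C@H](OC(C)=O)[C@H](C=C(C)C)OC(C)=O)C[C@@H](O[Si](C)(C)C(C)(C)C)C(=C)[C@@H]2C[C@@H]1O[Si](C)(C)C(C)(C)C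
F8 | step 14 | 3,9-bis(tert-butyldimethylsilyl) ether of the target | C=C1[C@H]2[C@H](O)[C@H]([C@@H](C)[C@H](OC(C)=O)[C@H](C=C(C)C)OC(C)=O)C[C@@H](O[Si](C)(C)C(C)(C)C)C(=C)[C@@H]2C[C@@H]1O[Si](C)(C)C(C)(C)C
F9 | step 13 | C6 epimer (6β-alcohol) of 25 | C=C1[C@H]2[C@@H](O)[C@H]([C@@H](C)[C@H](OC(C)=O)[C@H](C=C(C)C)OC(C)=O)CCC(=C)[C@@H]2CC1
F10 | step 13 | 6α-chloroacetate of 25 | C=C1[C@H]2[C@H](OC(=O)CCl)[C@H]([C@@H](C)[C@H](OC(C)=O)[C@H](C=C(C)C)OC(C)=O)CCC(=C)[C@@H]2CC1
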